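**Retrosynthetic overview**

1. Locants: ring A = O–C3(=O)–C2=C1–C10–C5–C4(Me2); ring B = C5 to C10; ring C = C8, C9, C11, C12, C13(=CH2), C14(CO2Me); ring D = C12, C13, C14, C15(=O), C16(OH)(Me), C17(=O). Enabling feature: the ring A oxygen sits on C4 next to C5, and the quaternary C10 is tied to the carboxyl carbon C3 by the cis C1=C2 bond, so ring A plus the C5–C10 bond of ring B is a C10–O butenolide with a C4=C5 prenyl alkene inserted into its C–O bond.
2. Key disconnection: O–C4 and C5–C10 at once, which opens rings A and B to butenolide 17 carrying a 4-methylpent-3-enyl chain on C8 (run forward as a Lewis acid-induced alkene insertion into the lactone C–O bond).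
3. 17 comes from methyl ketone 12 by Felkin–Anh alkynylation and cis-reduction/lactonization; this fixes the C10–O centre that is inverted in the key step.
4. The bicyclo[3.3.1]nonane 12 (rings C and D) comes from the dearomatized orsellinate 10 by a Cope shift (C8–C14) and a vinylogous Michael closure (C11–C12); 10 comes from arene 3 and allyl carbonate 9 by asymmetric dearomative allylation, and 9 from but-2-yn-1-ol by carbomagnesiation/acylation.
5. Ring order: D (arene) → C (steps 5 and 6) → B and A together (step 9); the C16 hydroxyl is added last (step 10).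

Key step: step 9

Remark: 12 and 15 to 18 are written as 1,3-diketones; C16 is enolizable there and is left undefined until step 10.

**Route**

Step 1
Reactants: 1 methyl 2,4-dihydroxy-3,6-dimethylbenzoate
Product: 2 methyl 5-formyl-2,4-dihydroxy-3,6-dimethylbenzoate
Conditions: Cl2CHOMe, TiCl4, CH2Cl2, 0 °C; then aq. HCl
Reagents that add atoms: dichloromethyl methyl ether (COC(Cl)Cl); water (O)
Why: Rieche formylation: the TiCl4-activated dichloromethyl ether attacks the only unsubstituted ring carbon, which is ortho to the free 4-hydroxyl, and hydrolysis of the α-chloro ether gives the aldehyde.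

Step 2
Reactants: 2 methyl 5-formyl-2,4-dihydroxy-3,6-dimethylbenzoate
Product: 3 methyl 2,4-dihydroxy-3,5,6-trimethylbenzoate
Conditions: H2 (3 atm), Pd/C, AcOH, 25 °C
Reagents that add atoms: none
Why: Catalytic hydrogenolysis of an electron-rich ortho-hydroxybenzaldehyde runs through the benzylic alcohol to the methyl group and should leave ester and arene untouched.

Step 3
Reactants: 4 but-2-yn-1-ol; 5 5-bromo-2-methylpent-2-ene
Product: 8 (3Z)-3-(hydroxymethyl)-4,8-dimethylnona-3,7-dien-2-one, via 4-methylpent-3-enylmagnesium bromide 6 (not isolated), via 2-bromomagnesio-3,7-dimethylocta-2,6-dienyloxymagnesium bromide 7 (not isolated)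
Conditions: Mg, THF, 25 °C; then 4, Fe(acac)3 (10 mol %), THF, −78 to 0 °C; then MeC(O)N(OMe)Me, 0 to 25 °C; aq. NH4Cl
Reagents that add atoms: N-methoxy-N-methylacetamide (CC(=O)N(C)OC)
Why: Hydroxyl-directed iron-catalysed syn-carbomagnesiation of a propargylic alcohol delivers the alkyl group to the distal alkyne carbon, so in 7 the C–Mg bond is cis to the 4-methylpentenyl chain and the CH2O group cis to the methyl group, and acylation of this alkenylmagnesium with a Weinreb amide keeps that geometry, which fixes the tetrasubstituted (3Z) alkene.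

Step 4
Reactants: 8 (3Z)-3-(hydroxymethyl)-4,8-dimethylnona-3,7-dien-2-one
Product: 9 (2Z)-2-acetyl-3,7-dimethylocta-2,6-dien-1-yl methyl carbonate
Conditions: ClCO2Me, pyridine, CH2Cl2, 0 °C
Reagents that add atoms: methyl chloroformate (COC(=O)Cl)
Why: O-acylation of the primary allylic alcohol with a chloroformate gives the carbonate that serves as leaving group in the palladium step.

Step 5
Reactants: 3 methyl 2,4-dihydroxy-3,5,6-trimethylbenzoate; 9 (2Z)-2-acetyl-3,7-dimethylocta-2,6-dien-1-yl methyl carbonate
Product: 10 methyl (3R)-3-[(2Z)-2-acetyl-3,7-dimethylocta-2,6-dien-1-yl]-6-hydroxy-2,3,5-trimethyl-4-oxocyclohexa-1,5-diene-1-carboxylate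
Conditions: Pd2(dba)3·CHCl3 (2.5 mol %), DACH-phenyl Trost ligand (7.5 mol %, antipode chosen for the 3R product in a test run), 1,4-dioxane, 25 °C
Reagents that add atoms: none
Why: Palladium-catalysed asymmetric allylic dearomatization (Tsuji–Trost type): zerovalent palladium ionizes the carbonate, the methoxide set free deprotonates the 4-hydroxyl, and the methyl-bearing ring carbon ortho to it attacks the CH2 end of the π-allyl unit (O-allylation is reversible under these conditions, C-allylation is not), the chiral ligand choosing the face of the prochiral arene carbon and so setting the quaternary centre, while the alkene geometry is kept because syn–anti exchange would need a σ-bond to the fully substituted allyl terminus.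

Step 6
Reactants: 10 methyl (3R)-3-[(2Z)-2-acetyl-3,7-dimethylocta-2,6-dien-1-yl]-6-hydroxy-2,3,5-trimethyl-4-oxocyclohexa-1,5-diene-1-carboxylate
Product: 12 methyl (1R,2S,3R,5R)-3-acetyl-2,5,7-trimethyl-9-methylidene-2-(4-methylpent-3-en-1-yl)-6,8-dioxobicyclo[3.3.1]nonane-1-carboxylate, via Cope product 11 (not isolated)
Conditions: toluene, 100 °C; then DBU (1.5 equiv), 60 °C; aq. NH4Cl
Reagents that add atoms: none
Why: Cope rearrangement of a 6-allylcyclohexa-2,4-dienone to the 4-allylcyclohexa-2,5-dienone (the second stage of a para-Claisen rearrangement) moves the chain suprafacially through a chair array, so the centre of 10 is relayed into the new C14 and C8 centres and the methyl group cis to the CH2 terminus ends axial on ring C; DBU then drives a vinylogous Michael addition in which the γ-dienolate carbon next to the ring ketone adds to the new α-methylene ketone on the face that already carries the chain (C12 fixed by the ring, C13 methylene formed), only this adduct being stored as a stabilized β-diketonate so that reversible additions through C16 should drain into 12, and the C9 acetyl group equilibrates to the exo position.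

Step 7
Reactants: 12 methyl (1R,2S,3R,5R)-3-acetyl-2,5,7-trimethyl-9-methylidene-2-(4-methylpent-3-en-1-yl)-6,8-dioxobicyclo[3.3.1]nonane-1-carboxylate; 13 ethyl propiolate
Product: 15 ethyl (4S)-4-hydroxy-4-[(1R,2S,3R,5R)-1-(methoxycarbonyl)-2,5,7-trimethyl-9-methylidene-2-(4-methylpent-3-en-1-yl)-6,8-dioxobicyclo[3.3.1]nonan-3-yl]pent-2-ynoate, via lithium ethyl propiolate 14 (not isolated)
Conditions: 13 (3 equiv), LiN(SiMe3)2 (4 equiv), THF, −78 °C; then 12, CeCl3, −78 to −40 °C; aq. NH4Cl
Reagents that add atoms: none
Why: 1,2-Addition of a lithium acetylide to the methyl ketone (ring D is masked as its diketonate by the extra equivalent of base, CeCl3 suppresses enolization) should follow the Felkin–Anh model, the nucleophile entering anti to the quaternary C8 substituent of C9 and past the C9 hydrogen, which gives the (4S) carbinol.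

Step 8
Reactants: 15 ethyl (4S)-4-hydroxy-4-[(1R,2S,3R,5R)-1-(methoxycarbonyl)-2,5,7-trimethyl-9-methylidene-2-(4-methylpent-3-en-1-yl)-6,8-dioxobicyclo[3.3.1]nonan-3-yl]pent-2-ynoate
Product: 17 methyl (1R,2S,3R,5R)-2,5,7-trimethyl-9-methylidene-3-[(2R)-2-methyl-5-oxo-2,5-dihydrofuran-2-yl]-2-(4-methylpent-3-en-1-yl)-6,8-dioxobicyclo[3.3.1]nonane-1-carboxylate, via cis-hydroxy enoate 16 (not isolated)
Conditions: H2 (1 atm), Pd/CaCO3 poisoned with Pb(OAc)2, quinoline, EtOAc, 25 °C; then pyridinium p-toluenesulfonate (cat.), CH2Cl2, 25 °C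
Reagents that add atoms: none
Why: Semi-hydrogenation of the ynoate over poisoned palladium gives the cis enoate without touching the tri- and 1,1-disubstituted alkenes, and the cis γ-hydroxy ester lactonizes to the butenolide with retention at C10.

Step 9
Reactants: 17 methyl (1R,2S,3R,5R)-2,5,7-trimethyl-9-methylidene-3-[(2R)-2-methyl-5-oxo-2,5-dihydrofuran-2-yl]-2-(4-methylpent-3-en-1-yl)-6,8-dioxobicyclo[3.3.1]nonane-1-carboxylate
Product: 18 16-deoxy form of the target lactone (rings A to D closed; ring D a 2-methyl-1,3-diketone)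
Conditions: MeAlCl2 (4 equiv), CH2Cl2, −78 to −30 °C; aq. KNaC4H4O6
Reagents that add atoms: none
Why: Proposed new method: MeAlCl2 binds the lactone carbonyl of 17 and the tertiary C10–O bond breaks while the C4=C5 π bond attacks C10 from the rear (ring B, 6-exo, chair), which leaves a tertiary C4 cation beside an aluminium carboxylate held on the cis C1=C2 bond; this carboxylate closes on C4 to the seven-membered lactone (ring A, by oxygen capture of the exocyclic cation), so the net event is insertion of the alkene into the butenolide C–O bond, the reasoning being that a tert-alkyl ester is the ester class that cleaves by alkyl–oxygen heterolysis and that the carboxylate can reach C4 only after C5 has bonded to C10. The closest known reaction types are Friedel–Crafts alkylations with γ-lactones and AlCl3 (C–O ionization of a lactone), epoxide-initiated cation–olefin cyclizations under MeAlCl2 (rear-side opening at a tertiary carbon by an alkene) and carboxylic acid-terminated polyene cyclizations. C10 is set by inversion of the Felkin-derived C10–O centre: in the planar butenolide the breaking bond lies in the ring plane, orthogonal to the C1=C2 π system, so no allyl cation can assist and the alkene has to push from behind, which places the C10 methyl axial and C1 equatorial. C5 is set by the chair in which the developing isopropyl cation is equatorial on a chain that is anchored trans-diequatorially on ring C, which gives the trans A/B fusion. The step needs ring closure to win over proton loss at C10 or C4 and over attack at the lactone β-carbon: the non-basic aluminate counter-ion at low temperature, the 1,5 placement of carboxylate and C4 cation and the six- versus seven-membered ring sizes secure this, the C13 methylene is remote and flanked by two quaternary carbons, and the ring D diketone is parked as its aluminium enolate.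

Step 10
Reactants: 18 16-deoxy form of the target lactone
Product: 19 the target meroterpenoid lactone (16-hydroxy compound, single enantiomer)
Conditions: DBU (1.2 equiv), 3-phenyl-2-(phenylsulfonyl)oxaziridine (1.3 equiv), THF, −40 to 0 °C
Reagents that add atoms: 3-phenyl-2-(phenylsulfonyl)oxaziridine (O=S(=O)(c1ccccc1)N1OC1c1ccccc1)
Why: Electrophilic α-hydroxylation of the diketonate with an N-sulfonyloxaziridine (Davis oxidation) should deliver oxygen to the exo face of ring D, away from ring C, which places the hydroxyl exo and the C16 methyl endo as in the target, while the conjugated lactone and the hindered methylene are inert to this oxidant.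

**Compound list**

1 | methyl 2,4-dihydroxy-3,6-dimethylbenzoate | COC(=O)c1c(C)cc(O)c(C)c1O | starting material
2 | methyl 5-formyl-2,4-dihydroxy-3,6-dimethylbenzoate | COC(=O)c1c(C)c(C=O)c(O)c(C)c1O | intermediate
3 | methyl 2,4-dihydroxy-3,5,6-trimethylbenzoate | COC(=O)c1c(C)c(C)c(O)c(C)c1O | intermediate
4 | but-2-yn-1-ol | CC#CCO | starting material
5 | 5-bromo-2-methylpent-2-ene | CC(C)=CCCBr | starting material
6 | (4-methylpent-3-en-1-yl)magnesium bromide | CC(C)=CCC[Mg]Br | intermediate
7 | bromomagnesium (2Z)-2-(bromomagnesio)-3,7-dimethylocta-2,6-dien-1-olate (CH2O cis to the C3 methyl) | C/C(CCC=C(C)C)=C(\CO[Mg]Br)[Mg]Br | intermediate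
8 | (3Z)-3-(hydroxymethyl)-4,8-dimethylnona-3,7-dien-2-one | CC(=O)/C(CO)=C(/C)CCC=C(C)C | intermediate
9 | (2Z)-2-acetyl-3,7-dimethylocta-2,6-dien-1-yl methyl carbonate | CC(=O)/C(COC(=O)OC)=C(/C)CCC=C(C)C | intermediate
10 | methyl (3R)-3-[(2Z)-2-acetyl-3,7-dimethylocta-2,6-dien-1-yl]-6-hydroxy-2,3,5-trimethyl-4-oxocyclohexa-1,5-diene-1-carboxylate | COC(=O)C1=C(C)[C@@](C)(C/C(C(C)=O)=C(\C)CCC=C(C)C)C(=O)C(C)=C1O | intermediate
11 | methyl (1S)-1-[(3S)-2-acetyl-3,7-dimethylocta-1,6-dien-3-yl]-2-hydroxy-3,5,6-trimethyl-4-oxocyclohexa-2,5-diene-1-carboxylate | COC(=O)[C@]1([C@@](C)(CCC=C(C)C)C(=C)C(C)=O)C(C)=C(C)C(=O)C(C)=C1O | intermediate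
12 | methyl (1R,2S,3R,5R)-3-acetyl-2,5,7-trimethyl-9-methylidene-2-(4-methylpent-3-en-1-yl)-6,8-dioxobicyclo[3.3.1]nonane-1-carboxylate (acetyl exo; position 7 = C16, undefined) | C=C1[C@@]2(C)C[C@@H](C(C)=O)[C@](C)(CCC=C(C)C)[C@]1(C(=O)OC)C(=O)C(C)C2=O | intermediate
13 | ethyl propiolate | C#CC(=O)OCC | starting material
14 | lithium ethyl propiolate | [Li]C#CC(=O)OCC | intermediate
15 | ethyl (4S)-4-hydroxy-4-[(1R,2S,3R,5R)-1-(methoxycarbonyl)-2,5,7-trimethyl-9-methylidene-2-(4-methylpent-3-en-1-yl)-6,8-dioxobicyclo[3.3.1]nonan-3-yl]pent-2-ynoate | C=C1[C@@]2(C)C[C@@H]([C@](C)(O)C#CC(=O)OCC)[C@](C)(CCC=C(C)C)[C@]1(C(=O)OC)C(=O)C(C)C2=O | intermediate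
16 | ethyl (2Z,4R)-4-hydroxy-4-[(1R,2S,3R,5R)-1-(methoxycarbonyl)-2,5,7-trimethyl-9-methylidene-2-(4-methylpent-3-en-1-yl)-6,8-dioxobicyclo[3.3.1]nonan-3-yl]pent-2-enoate | C=C1[C@@]2(C)C[C@@H]([C@](C)(O)/C=C\C(=O)OCC)[C@](C)(CCC=C(C)C)[C@]1(C(=O)OC)C(=O)C(C)C2=O | intermediate
17 | methyl (1R,2S,3R,5R)-2,5,7-trimethyl-9-methylidene-3-[(2R)-2-methyl-5-oxo-2,5-dihydrofuran-2-yl]-2-(4-methylpent-3-en-1-yl)-6,8-dioxobicyclo[3.3.1]nonane-1-carboxylate | C=C1[C@@]2(C)C[C@@H]([C@@]3(C)C=CC(=O)O3)[C@](C)(CCC=C(C)C)[C@]1(C(=O)OC)C(=O)C(C)C2=O | intermediate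
18 | 16-deoxy form of the target lactone (as 19, but C16 bears hydrogen and methyl and is undefined) | C=C1[C@@]2(C)C[C@H]3[C@]4(C)C=CC(=O)OC(C)(C)[C@H]4CC[C@]3(C)[C@]1(C(=O)OC)C(=O)C(C)C2=O | intermediate
19 | the target meroterpenoid lactone: seven-membered 1,2-unsaturated lactone ring A with gem-dimethyl C4; rings A/B and B/C trans-fused; drawn with rings A to C flat, the methyl groups on C8, C10 and C12 and the C14 methyl ester on wedges, the hydrogens on C5 and C9 and the C15–C16–C17 diketone bridge on hashes; C13 methylidene; C16 hydroxyl exo (away from ring C), C16 methyl endo | C=C1[C@@]2(C)C[C@H]3[C@]4(C)C=CC(=O)OC(C)(C)[C@H]4CC[C@]3(C)[C@]1(C(=O)OC)C(=O)[C@@](C)(O)C2=O | target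

**Step count and risks**

Total step count: 10. Longest linear sequence: 8 steps (steps 3 to 10 from 4 and 5; equally steps 1, 2 and 5 to 10 from 1).

Steps most likely to fail:

1. Step 9 (proposed new method). What may go wrong: C10–O heterolysis runs ahead of the rear-side alkene attack, so that a free, rotating allyl cation erases the C10 configuration or loses a proton; or the C4 cation loses a proton before the carboxylate closes. The fallback sets out from 15 and comes back at 18, using known reaction types only. 15 is dehydrated toward the C10 methyl group (POCl3, pyridine, 0 °C) to the 1,3-enyne ester F1. Semi-hydrogenation over Pd/CaCO3 poisoned with Pb(OAc)2 gives the (2Z)-2,4-dienoate F2. LiOH (THF–H2O, 0 °C) cleaves the unhindered ethyl ester to the (2Z)-dienoic acid F3. ClSO3H (2-nitropropane, −78 °C) then protonates the terminal CH2 of the diene and starts a proton-initiated cation–olefin cyclization that is terminated by the carboxylic acid (the homofarnesylic acid to sclareolide type of lactonization), which closes rings B and A to 18.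

2. Step 6. What may go wrong: the base scrambles the E/Z geometry of the tetrasubstituted enone before the Cope shift (erosion at C8), or the Michael closure runs through C16, the central carbon of the vinylogous acid. The fallback sets out from 10 and comes back at 12. 10 is heated without base (toluene, 100 °C) and 11 is isolated. Me3SiCHN2 (MeOH–toluene, 0 °C) converts its vinylogous acid into the methyl enol ether F4, which has no acidic hydroxyl. Catalytic KOC(CH3)3 in tert-butanol then effects the vinylogous Michael closure under equilibrating conditions, the conjugated bicyclic vinylogous ester F5 being the thermodynamic adduct. Aqueous HCl (2 M) in THF hydrolyses the enol ether to 12.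

3. Step 5. What may go wrong: O-allylation or allylation at C16 instead of the methyl-bearing carbon next to the 4-oxygen, palladium-mediated re-ionization of the product, or poor facial discrimination by the ligand. The fallback sets out from 8 (with 3) and comes back at 10. 8 is converted with PBr3 (Et2O, 0 °C) into the allylic bromide F6. The lithium phenolate of 3 (LiN(SiMe3)2, toluene, 0 °C) is C-alkylated with it, a dearomative alkylation of the kind known for orsellinate esters with allylic bromides, to give racemic 10. The enantiomers are separated by preparative chromatography on a chiral stationary phase; 10 goes on and its antipode, the (3S)-dienone F7, is set aside.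

Further compounds
F1 | step 9 | ethyl 4-[(1R,2S,5R)-1-(methoxycarbonyl)-2,5,7-trimethyl-9-methylidene-2-(4-methylpent-3-en-1-yl)-6,8-dioxobicyclo[3.3.1]nonan-3-yl]pent-4-en-2-ynoate (1,3-enyne ester, exo substituent on the bicycle) | C=C1[C@@]2(C)C[C@@H](C(=C)C#CC(=O)OCC)[C@](C)(CCC=C(C)C)[C@]1(C(=O)OC)C(=O)C(C)C2=O
F2 | step 9 | ethyl (2Z)-4-[(1R,2S,5R)-1-(methoxycarbonyl)-2,5,7-trimethyl-9-methylidene-2-(4-methylpent-3-en-1-yl)-6,8-dioxobicyclo[3.3.1]nonan-3-yl]penta-2,4-dienoate (exo substituent on the bicycle) | C=C1[C@@]2(C)C[C@@H](C(=C)/C=C\C(=O)OCC)[C@](C)(CCC=C(C)C)[C@]1(C(=O)OC)C(=O)C(C)C2=O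
F3 | step 9 | (2Z)-4-[(1R,2S,5R)-1-(methoxycarbonyl)-2,5,7-trimethyl-9-methylidene-2-(4-methylpent-3-en-1-yl)-6,8-dioxobicyclo[3.3.1]nonan-3-yl]penta-2,4-dienoic acid (exo substituent on the bicycle) | C=C1[C@@]2(C)C[C@@H](C(=C)/C=C\C(=O)O)[C@](C)(CCC=C(C)C)[C@]1(C(=O)OC)C(=O)C(C)C2=O
F4 | step 6 | methyl (1S)-1-[(3S)-2-acetyl-3,7-dimethylocta-1,6-dien-3-yl]-4-methoxy-3,5,6-trimethyl-2-oxocyclohexa-3,5-diene-1-carboxylate | COC(=O)[C@]1([C@@](C)(CCC=C(C)C)C(=C)C(C)=O)C(C)=C(C)C(OC)=C(C)C1=O
F5 | step 6 | methyl (1R,2S,3R,5R)-3-acetyl-6-methoxy-2,5,7-trimethyl-9-methylidene-2-(4-methylpent-3-en-1-yl)-8-oxobicyclo[3.3.1]non-6-ene-1-carboxylate | C=C1[C@@]2(C)C[C@@H](C(C)=O)[C@](C)(CCC=C(C)C)[C@]1(C(=O)OC)C(=O)C(C)=C2OC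
F6 | step 5 | (3E)-3-(bromomethyl)-4,8-dimethylnona-3,7-dien-2-one | CC(=O)/C(CBr)=C(/C)CCC=C(C)C
F7 | step 5 | methyl (3S)-3-[(2Z)-2-acetyl-3,7-dimethylocta-2,6-dien-1-yl]-6-hydroxy-2,3,5-trimethyl-4-oxocyclohexa-1,5-diene-1-carboxylate | COC(=O)C1=C(C)[C@](C)(C/C(C(C)=O)=C(\C)CCC=C(C)C)C(=O)C(C)=C1O
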